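The quinone ring (numbered C1(=O), C2(OH), C3(side chain), C4(=O), C5(OMe), C6(H)) is the enol form of a cyclohex-5-ene-1,2,4-trione. The enolic C2(OH)=C3(alkyl) bond is therefore disconnected as a Dieckmann acylation of C3 (α to the C4 carbonyl) by an oxalyl ester carbon C2, at the oxidation level of the target. The acyclic cis-ene-dione needed, C1(=O)–C6H=C5(OMe)–C4(=O), is latent in a temporary furan ring, methyl 5-[(3R)-3-acetoxytetradecyl]-4-methoxyfuran-2-carboxylate, which fixes the cis geometry and the methoxy position. One operation (dimethyldioxirane opening, then LiN(SiMe3)2) turns the furan into the quinone, with the acetate stereocentre, set from (R)-epichlorohydrin, already in place.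

Key step: step 7

Remark: the target is treated as the stable 2-hydroxy-1,4-benzoquinone tautomer of the trione that the ring closure produces; compounds 1, 2 and 7 are taken as commercially available.

Step 1
Reactants: 1 (R)-epichlorohydrin; 2 decylmagnesium bromide
Product: 4 (2R)-2-undecyloxirane, via (2R)-1-chlorotridecan-2-ol 3 (not isolated)
Conditions: CuI (5 mol%), THF, −40 → 0 °C; aq. NH4Cl; crude 3, powdered NaOH, Et2O, rt
Reagents that add atoms: none
Why: Copper-catalysed Grignard opening of the epoxide at its unsubstituted terminus followed by Williamson closure of the chlorohydrin onto CH2Cl should give the homologated epoxide, the stereocentre of 1 being carried through untouched (descriptor stays R).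

Step 2
Reactants: 4 (2R)-2-undecyloxirane
Product: 5 (3R)-tetradec-1-en-3-ol
Conditions: Me3S+ I− (3 equiv), nBuLi (2.9 equiv), THF, −10 °C → rt
Reagents that add atoms: trimethylsulfonium iodide, C[S+](C)C.[I-]
Why: Dimethylsulfonium methylide should open the terminal epoxide carbon and the resulting β-sulfonium alkoxide should eliminate Me2S under excess ylide (one-carbon epoxide-to-allylic-alcohol homologation), leaving the carbinol centre unchanged.

Step 3
Reactants: 5 (3R)-tetradec-1-en-3-ol
Product: 6 (3R)-tetradec-1-en-3-yl acetate
Conditions: Ac2O, pyridine, DMAP (cat.), CH2Cl2, 0 °C → rt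
Reagents that add atoms: acetic anhydride, CC(=O)OC(C)=O
Why: DMAP-catalysed O-acylation of a secondary alcohol proceeds with retention, so the final acetate is installed before any base-sensitive quinone chemistry.

Step 4
Reactants: 7 methyl 4-bromofuran-2-carboxylate
Product: 8 methyl 4-methoxyfuran-2-carboxylate
Conditions: MeOH (5 equiv), Pd2(dba)3 (1 mol%), tBuBrettPhos (2.5 mol%), Cs2CO3, toluene, 80 °C
Reagents that add atoms: methanol, CO
Why: Buchwald–Hartwig-type C–O coupling of an electron-poor heteroaryl bromide, in which the bulky biaryl phosphine should favour C–O reductive elimination over β-hydride elimination of the palladium methoxide; methoxide cannot scramble a methyl ester.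

Step 5
Reactants: 8 methyl 4-methoxyfuran-2-carboxylate
Product: 9 methyl 5-bromo-4-methoxyfuran-2-carboxylate
Conditions: NBS (1.05 equiv), MeCN, 0 °C, dark
Reagents that add atoms: N-bromosuccinimide, O=C1CCC(=O)N1Br
Why: Electrophilic bromination should occur at C5, the only free α-position of the furan and ortho to the donor methoxy group, and not at the β-position C3 next to the ester.

Step 6
Reactants: 6 (3R)-tetradec-1-en-3-yl acetate; 9 methyl 5-bromo-4-methoxyfuran-2-carboxylate
Product: 11 methyl 5-[(3R)-3-(acetyloxy)tetradecyl]-4-methoxyfuran-2-carboxylate, via B-alkyl-9-BBN borane 10 (not isolated)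
Conditions: 6, 9-BBN (1.3 equiv), THF, 0 °C → rt; then 9, PdCl2(dppf) (5 mol%), 3 M aq. K3PO4, DMF, rt → 45 °C
Reagents that add atoms: none
Why: Anti-Markovnikov hydroboration places boron on C1 (γ to the acetate, so no β-elimination) and B-alkyl Suzuki–Miyaura coupling with the 2-bromofuran should form the sp3–sp2 bond without touching the stereocentre.

Step 7
Reactants: 11 methyl 5-[(3R)-3-(acetyloxy)tetradecyl]-4-methoxyfuran-2-carboxylate
Product: 14 (2R)-1-(2-hydroxy-5-methoxy-3,6-dioxocyclohexa-1,4-dien-1-yl)tridecan-2-yl acetate, via cis-ene-dione ester 12 (not isolated), via cyclohexenetrione tautomer 13 (not isolated)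
Conditions: DMDO (1.05 equiv), acetone, −78 → 0 °C; evaporate cold; LiN(SiMe3)2 (1.1 equiv), THF (0.02 M), −78 → 0 °C; cold 1 M HCl
Reagents that add atoms: dimethyldioxirane, CC1(C)OO1
Why: Dimethyldioxirane should epoxidise the electron-rich C4=C5 enol-ether bond of the furan, and the epoxide opens in the usual furan-to-ene-dione manner to 12, the furan oxygen becoming the C2 ketone oxygen and the cis C3=C4 geometry being inherited from the ring. Deprotonation of 12 at C6, its only ketone α-position, gives a lithium enolate that acylates the oxalyl ester carbon C1 with loss of methoxide, an intramolecular Claisen (Dieckmann) condensation of the kind used in classical oxalate-based hydroxyquinone syntheses; this joins the side-chain-bearing carbon to the future C–OH carbon. The carbocycle closes in the favoured 6-(enolendo)-exo-trig mode, whereas aldol attack on the C2 ketone would be a disfavoured and reversible 5-(enolendo)-exo-trig closure. Trione 13 is a vinylogous acid and should be deprotonated at once by the liberated methoxide, so the closure becomes irreversible and acidification delivers the hydroxyquinone tautomer 14 with no redox step. No new stereocentre is formed, and the acetate-bearing centre lies two carbons from the enolate and cannot epimerise. The step needs C- over O-acylation and attack on the oxalyl ester rather than the acetate; these should be secured by lithium chelation to the 1,2-dicarbonyl unit, by the much higher electrophilicity of the α-keto ester, by the use of only 1.1 equiv of a non-nucleophilic amide at low temperature, and by the thermodynamic sink of the hydroxyquinone anion.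

Compound list
1 | (R)-epichlorohydrin, (2R)-2-(chloromethyl)oxirane | ClC[C@H]1CO1 | starting material
2 | decylmagnesium bromide | CCCCCCCCCC[Mg]Br | starting material
3 | (2R)-1-chlorotridecan-2-ol | ClC[C@H](O)CCCCCCCCCCC | intermediate (not isolated)
4 | (2R)-2-undecyloxirane, (R)-1,2-epoxytridecane | CCCCCCCCCCC[C@@H]1CO1 | intermediate
5 | (3R)-tetradec-1-en-3-ol | CCCCCCCCCCC[C@@H](O)C=C | intermediate
6 | (3R)-tetradec-1-en-3-yl acetate | CCCCCCCCCCC[C@@H](OC(C)=O)C=C | intermediate
7 | methyl 4-bromofuran-2-carboxylate | COC(=O)c1cc(Br)co1 | starting material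
8 | methyl 4-methoxyfuran-2-carboxylate | COC(=O)c1cc(OC)co1 | intermediate
9 | methyl 5-bromo-4-methoxyfuran-2-carboxylate | COC(=O)c1cc(OC)c(Br)o1 | intermediate
10 | 9-[(3S)-3-(acetyloxy)tetradecyl]-9-borabicyclo[3.3.1]nonane (same spatial arrangement as 6; the descriptor changes only because boron ranks below carbon) | CCCCCCCCCCC[C@@H](OC(C)=O)CCB1C2CCCC1CCC2 | intermediate (not isolated)
11 | methyl 5-[(3R)-3-(acetyloxy)tetradecyl]-4-methoxyfuran-2-carboxylate | CCCCCCCCCCC[C@@H](OC(C)=O)CCc1oc(C(=O)OC)cc1OC | intermediate
12 | methyl (3E,8R)-8-(acetyloxy)-4-methoxy-2,5-dioxononadec-3-enoate (C2 and C5 carbonyls cis on the C3=C4 bond) | CCCCCCCCCCC[C@@H](OC(C)=O)CCC(=O)/C(OC)=C\C(=O)C(=O)OC | intermediate (not isolated)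
13 | (2R)-1-(3-methoxy-2,5,6-trioxocyclohex-3-en-1-yl)tridecan-2-yl acetate (ring CH epimers, enolises on) | CCCCCCCCCCC[C@@H](OC(C)=O)CC1C(=O)C(=O)C=C(OC)C1=O | intermediate (not isolated)
14 | (2R)-1-(2-hydroxy-5-methoxy-3,6-dioxocyclohexa-1,4-dien-1-yl)tridecan-2-yl acetate | CCCCCCCCCCC[C@H](CC1=C(O)C(=O)C=C(OC)C1=O)OC(C)=O | target

Total step count: 7. Longest linear sequence: 5 steps (steps 1, 2, 3, 6, 7 from (R)-epichlorohydrin); the furan branch (steps 4, 5) joins at step 6.

Steps most likely to fail

1. Step 7. The electron-rich furan or the ene-dione may be over-oxidised. In the base stage the kinetic lithium enolate may transfer the side-chain acetyl group to carbon (Baker–Venkataraman-type), acylate on oxygen, or the electrophilic ene-trione may oligomerise before closing. Fallback: the sequence sets out from 11, is stopped after the dimethyldioxirane stage and uses crude 12. Treatment with NaOMe (2.5 equiv) in MeOH, 0 °C → rt, should effect the same Dieckmann closure under fully reversible alkoxide conditions, which funnel O-acylated or aldol by-products to the quinone anion. The acetate is deliberately lost by methanolysis, and careful acidification to pH 3 should give 2-hydroxy-3-[(2R)-2-hydroxytridecyl]-5-methoxycyclohexa-2,5-diene-1,4-dione F1. Ac2O, pyridine and DMAP should then give the diacetate (2R)-1-[2-(acetyloxy)-5-methoxy-3,6-dioxocyclohexa-1,4-dien-1-yl]tridecan-2-yl acetate F2. Its quinonyl enol acetate, a vinylogous anhydride, should be cleaved selectively with NaHCO3 in aqueous MeOH at 0 °C, coming back to the route at 14.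

2. Step 6. Transmetalation of the alkylborane may be slow, so that protodebromination of 9 competes, and the aqueous phosphate may partly hydrolyse the acetate or the methyl ester. Fallback: a base-free Negishi coupling that sets out from 6 and 9. Borane 10 is oxidised with NaBO3·4H2O (THF/H2O, rt) to (3R)-1-hydroxytetradecan-3-yl acetate F3. Appel iodination (I2, PPh3, imidazole, CH2Cl2, 0 °C) gives (3R)-1-iodotetradecan-3-yl acetate F4. Zinc dust with LiCl in THF gives [(3R)-3-(acetyloxy)tetradecyl]zinc iodide F5, which is coupled with 9 using Pd(OAc)2 and SPhos in THF at rt, coming back to the route at 11.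

3. Step 4. The palladium methoxide may undergo β-hydride elimination and reduce the C–Br bond, or the catalyst may be deactivated by the furan ester. Fallback: oxygen is introduced through boron, setting out from 7. Miyaura borylation (B2pin2, PdCl2(dppf), KOAc, dioxane, 80 °C) gives methyl 4-(4,4,5,5-tetramethyl-1,3,2-dioxaborolan-2-yl)furan-2-carboxylate F6. Oxidation (H2O2, aq. NaHCO3, THF, 0 °C) gives methyl 4-oxo-4,5-dihydrofuran-2-carboxylate F7, the keto form of the 4-hydroxyfuran. O-Methylation with the hard electrophile Me2SO4 (K2CO3, acetone) restores the aromatic furan and comes back to the route at 8.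

Further compounds
F1 | step 7 | 2-hydroxy-3-[(2R)-2-hydroxytridecyl]-5-methoxycyclohexa-2,5-diene-1,4-dione | CCCCCCCCCCC[C@@H](O)CC1=C(O)C(=O)C=C(OC)C1=O
F2 | step 7 | (2R)-1-[2-(acetyloxy)-5-methoxy-3,6-dioxocyclohexa-1,4-dien-1-yl]tridecan-2-yl acetate | CCCCCCCCCCC[C@@H](OC(C)=O)CC1=C(OC(C)=O)C(=O)C=C(OC)C1=O
F3 | step 6 | (3R)-1-hydroxytetradecan-3-yl acetate | CCCCCCCCCCC[C@@H](OC(C)=O)CCO
F4 | step 6 | (3R)-1-iodotetradecan-3-yl acetate | CCCCCCCCCCC[C@@H](OC(C)=O)CCI
F5 | step 6 | [(3R)-3-(acetyloxy)tetradecyl]zinc iodide | CCCCCCCCCCC[C@@H](OC(C)=O)CC[Zn]I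
F6 | step 4 | methyl 4-(4,4,5,5-tetramethyl-1,3,2-dioxaborolan-2-yl)furan-2-carboxylate | COC(=O)c1cc(B2OC(C)(C)C(C)(C)O2)co1
F7 | step 4 | methyl 4-oxo-4,5-dihydrofuran-2-carboxylate | COC(=O)C1=CC(=O)CO1
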